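**Retrosynthetic overview**

1. Feature: the central benzene ring is fully substituted, with a free OH on C1 and an OMe on C3 meta to each other across the benzyl-bearing C2, and carbon groups on C4 (4-hydroxybenzyl), C5 (3-methoxyphenethyl) and C6 (4-hydroxybenzyl). A 3-alkoxyphenol with carbon on every other ring atom is the pattern a vinylketene plus a 1-alkoxyalkyne delivers.
2. Target 23 ⇐ tris-benzyl ether 22 ⇐ α-diazo enone 10 (supplies C1, C4, C5, C6) + methoxyalkyne 17 (supplies C2, C3). Bonds made: C1–C2 and C3–C4 in the [2+2], C1–C6 in the 6π closure, after the Wolff shift has joined C4 to C5.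
3. 10 ⇐ (E)-enone 8 by diazo transfer ⇐ α-branched β-ketophosphonate 5 + arylacetaldehyde 7 (HWE); 5 ⇐ phosphonate 4 + ester 2.
4. 17 ⇐ lithium methoxyacetylide (from trichloroethylene via dichlorovinyl ether 13) + benzylic bromide 14.
5. Ring order: the four outer benzene rings are bought; the central ring is the only ring built (step 9), and step 10 only unmasks three phenols.

Key step: step 9

Assumption: the target has no stereocentre and no configurationally stable axis, so it is achiral and the given SMILES defines one constitution only; compounds 1, 3, 6, 11 and 14 are taken as catalogue chemicals.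

**Route**

Step 1
Reactants: 1 methyl 3-(4-hydroxyphenyl)propanoate
Product: 2 methyl 3-[4-(benzyloxy)phenyl]propanoate
Conditions: BnBr (1.1 eq), K2CO3 (1.5 eq), DMF, rt
Reagents that add atoms: benzyl bromide, BrCc1ccccc1
Why: Williamson ether synthesis on the phenoxide; anhydrous carbonate should leave the methyl ester untouched.

Step 2
Reactants: 3 1-(3-bromopropyl)-3-methoxybenzene
Product: 4 diethyl [3-(3-methoxyphenyl)propyl]phosphonate
Conditions: P(OEt)3 (3 eq, neat), 150 °C, EtBr distilled off
Reagents that add atoms: triethyl phosphite, CCOP(OCC)OCC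
Why: Michaelis–Arbuzov reaction of an unhindered primary bromide, which should proceed cleanly without competing elimination.

Step 3
Reactants: 4 diethyl [3-(3-methoxyphenyl)propyl]phosphonate; 2 methyl 3-[4-(benzyloxy)phenyl]propanoate
Product: 5 diethyl {6-[4-(benzyloxy)phenyl]-1-(3-methoxyphenyl)-4-oxohexan-3-yl}phosphonate (racemic)
Conditions: 4 (2.2 eq), n-BuLi (2.1 eq), THF, −78 °C; then 2, −78 → 0 °C; aq. NH4Cl
Reagents that add atoms: none
Why: Claisen-type acylation of the α-lithioalkylphosphonate by the ester, in which the second equivalent of carbanion deprotonates the product and prevents over-addition; the phenethyl branch is thus placed on the phosphonate carbon without alkylating a ketophosphonate with an elimination-prone phenethyl halide.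

Step 4
Reactants: 6 2-[4-(benzyloxy)phenyl]ethanol
Product: 7 2-[4-(benzyloxy)phenyl]acetaldehyde
Conditions: Dess–Martin periodinane (1.2 eq), CH2Cl2, 0 °C → rt; used at once
Reagents that add atoms: none
Why: Dess–Martin oxidation is non-basic and stops at the aldehyde, so the enolisable arylacetaldehyde should be obtained without self-condensation.

Step 5
Reactants: 5 diethyl {6-[4-(benzyloxy)phenyl]-1-(3-methoxyphenyl)-4-oxohexan-3-yl}phosphonate; 7 2-[4-(benzyloxy)phenyl]acetaldehyde
Product: 8 (E)-1,6-bis[4-(benzyloxy)phenyl]-4-[2-(3-methoxyphenyl)ethyl]hex-4-en-3-one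
Conditions: activated Ba(OH)2 (0.8 eq), THF/H2O (40:1), 0 °C → rt
Reagents that add atoms: none
Why: Horner–Wadsworth–Emmons olefination of an α-branched β-ketophosphonate under mild barium hydroxide conditions, expected to favour the E enone (benzyl group trans to the carbonyl); any Z isomer would converge in step 9 because this alkene carbon becomes aromatic.

Step 6
Reactants: 8 (E)-1,6-bis[4-(benzyloxy)phenyl]-4-[2-(3-methoxyphenyl)ethyl]hex-4-en-3-one
Product: 10 (E)-1,6-bis[4-(benzyloxy)phenyl]-2-diazo-4-[2-(3-methoxyphenyl)ethyl]hex-4-en-3-one, via trifluoroacetyl diketone 9 (not isolated)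
Conditions: LiHMDS (1.1 eq), THF, −78 °C; CF3CO2CH2CF3 (1.2 eq), −78 °C; aq. HCl work-up; then MsN3 (1.5 eq), Et3N (1.5 eq), H2O (1 eq), MeCN, rt
Reagents that add atoms: methanesulfonyl azide, CS(=O)(=O)N=[N+]=[N-]; 2,2,2-trifluoroethyl trifluoroacetate, O=C(OCC(F)(F)F)C(F)(F)F (its CF3CO group is carried by 9 only and is lost again)
Why: Detrifluoroacetylative diazo transfer, in which kinetic deprotonation at −78 °C should take the α′-CH2 through a cyclic transition state (the benzylic γ-CH2 lies trans to the carbonyl and is not reached), and the trifluoroacetyl group then activates that carbon for diazo transfer and leaves on the sulfonamide.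

Step 7
Reactants: 11 trichloroethylene
Product: 13 (E)-1,2-dichloro-1-methoxyethene, via dichloroethyne 12 (not isolated)
Conditions: KOMe (1.0 eq), MeOH (5 mol %), THF, −50 °C → rt; distillation
Reagents that add atoms: potassium methoxide, C[O-].[K+]
Why: Base-induced β-elimination to dichloroethyne followed by anti addition of methanol across it (elimination–addition), the dichloroethyne being kept in dilute solution throughout.

Step 8
Reactants: 13 (E)-1,2-dichloro-1-methoxyethene; 14 1-(benzyloxy)-4-(bromomethyl)benzene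
Product: 17 1-(benzyloxy)-4-(3-methoxyprop-2-yn-1-yl)benzene, via chloro(methoxy)ethyne 15 (not isolated), via lithium methoxyacetylide 16 (not isolated)
Conditions: n-BuLi (2.05 eq), THF, −78 → −40 °C; then 14, DMPU, −78 °C → rt
Reagents that add atoms: none
Why: Deprotonation/β-elimination and Cl–Li exchange should give the lithium alkoxyacetylide, whose SN2 alkylation by the activated benzylic bromide forms the ynol ether; the methyl ether has no β-hydrogen and so cannot fragment thermally to a ketene.

Step 9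
Reactants: 10 (E)-1,6-bis[4-(benzyloxy)phenyl]-2-diazo-4-[2-(3-methoxyphenyl)ethyl]hex-4-en-3-one; 17 1-(benzyloxy)-4-(3-methoxyprop-2-yn-1-yl)benzene
Product: 22 2,4,6-tris[4-(benzyloxy)benzyl]-3-methoxy-5-[2-(3-methoxyphenyl)ethyl]phenol, via vinylketene 18 (not isolated), via 4-alkenylcyclobutenone 19 (not isolated), via dienylketene 20 (not isolated), via cyclohexa-2,4-dienone 21 (not isolated)
Conditions: 17 (1.5 eq), hν (medium-pressure Hg lamp, Pyrex filter), degassed ClCH2CH2Cl (0.2 M), rt; then 80 °C (toluene, 110 °C, if the cyclobutenone persists)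
Reagents that add atoms: none
Why: Light expels N2 from 10 and the alkenyl group shifts from the carbonyl carbon to the diazo carbon (photochemical Wolff rearrangement, joining C4 to C5) to give vinylketene 18. The electrophilic ketene carbon C1 then bonds to the nucleophilic benzyl-bearing alkyne carbon C2 while the ketene α-carbon C4 bonds to the methoxy-bearing C3 in a [2+2] cycloaddition, giving 4-alkenylcyclobutenone 19. Further irradiation or heating opens 19 by 4π electrocyclic cleavage of C1–C4 to dienylketene 20, which closes C1–C6 and tautomerises from dienone 21 to phenol 22; this is the Danheiser benzannulation in its photochemical diazo-ketone variant. The central ring is closed by a 6π electrocyclisation of a ketene-terminated triene, and no stereocentre remains because the sp3 carbons of 19 and 21 are lost on ring opening and aromatisation. The selectivity needed is regiochemical (OMe meta to OH), and it is secured by the polarisation of the ynol ether, whose donor oxygen makes C2 the nucleophilic carbon; the ketene oxygen becomes the free C1–OH and the alkyne oxygen the C3–OMe, so the two oxygens are differentiated by connectivity. Pyrex-filtered light is chosen so that the diazo enone and not the aryl benzyl ethers absorbs, and either alkene geometry converges because C6 becomes aromatic.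

Step 10
Reactants: 22 2,4,6-tris[4-(benzyloxy)benzyl]-3-methoxy-5-[2-(3-methoxyphenyl)ethyl]phenol
Product: 23 2,4,6-tris(4-hydroxybenzyl)-3-methoxy-5-[2-(3-methoxyphenyl)ethyl]phenol
Conditions: H2 (1 atm), 10% Pd/C, EtOAc/MeOH, rt
Reagents that add atoms: none
Why: Catalytic hydrogenolysis should cleave the three O-benzyl ethers while the diarylmethane C–C bonds, the two methyl ethers and the arenes remain intact.

**Compound list**

1 | methyl 3-(4-hydroxyphenyl)propanoate | COC(=O)CCc1ccc(O)cc1 | starting material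
2 | methyl 3-[4-(benzyloxy)phenyl]propanoate | COC(=O)CCc1ccc(OCc2ccccc2)cc1 | intermediate
3 | 1-(3-bromopropyl)-3-methoxybenzene | COc1cccc(CCCBr)c1 | starting material
4 | diethyl [3-(3-methoxyphenyl)propyl]phosphonate | CCOP(=O)(OCC)CCCc1cccc(OC)c1 | intermediate
5 | diethyl {6-[4-(benzyloxy)phenyl]-1-(3-methoxyphenyl)-4-oxohexan-3-yl}phosphonate (racemic) | CCOP(=O)(OCC)C(CCc1cccc(OC)c1)C(=O)CCc1ccc(OCc2ccccc2)cc1 | intermediate
6 | 2-[4-(benzyloxy)phenyl]ethanol | OCCc1ccc(OCc2ccccc2)cc1 | starting material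
7 | 2-[4-(benzyloxy)phenyl]acetaldehyde | O=CCc1ccc(OCc2ccccc2)cc1 | intermediate
8 | (E)-1,6-bis[4-(benzyloxy)phenyl]-4-[2-(3-methoxyphenyl)ethyl]hex-4-en-3-one | O=C(CCc1ccc(OCc2ccccc2)cc1)/C(CCc1cccc(OC)c1)=C/Cc1ccc(OCc2ccccc2)cc1 | intermediate
9 | (E)-3-[4-(benzyloxy)benzyl]-7-[4-(benzyloxy)phenyl]-1,1,1-trifluoro-5-[2-(3-methoxyphenyl)ethyl]hept-5-ene-2,4-dione (racemic) | O=C(C(Cc1ccc(OCc2ccccc2)cc1)C(=O)C(F)(F)F)/C(CCc1cccc(OC)c1)=C/Cc1ccc(OCc2ccccc2)cc1 | intermediate (not isolated)
10 | (E)-1,6-bis[4-(benzyloxy)phenyl]-2-diazo-4-[2-(3-methoxyphenyl)ethyl]hex-4-en-3-one | [N-]=[N+]=C(Cc1ccc(OCc2ccccc2)cc1)C(=O)/C(CCc1cccc(OC)c1)=C/Cc1ccc(OCc2ccccc2)cc1 | intermediate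
11 | trichloroethylene | ClC=C(Cl)Cl | starting material
12 | dichloroethyne | ClC#CCl | intermediate (not isolated)
13 | (E)-1,2-dichloro-1-methoxyethene | CO/C(Cl)=C\Cl | intermediate
14 | 1-(benzyloxy)-4-(bromomethyl)benzene | BrCc1ccc(OCc2ccccc2)cc1 | starting material
15 | chloro(methoxy)ethyne | COC#CCl | intermediate (not isolated)
16 | lithium methoxyacetylide | [Li]C#COC | intermediate (not isolated)
17 | 1-(benzyloxy)-4-(3-methoxyprop-2-yn-1-yl)benzene | COC#CCc1ccc(OCc2ccccc2)cc1 | intermediate
18 | (E)-2-[4-(benzyloxy)benzyl]-5-[4-(benzyloxy)phenyl]-3-[2-(3-methoxyphenyl)ethyl]penta-1,3-dien-1-one | O=C=C(Cc1ccc(OCc2ccccc2)cc1)/C(CCc1cccc(OC)c1)=C/Cc1ccc(OCc2ccccc2)cc1 | intermediate (not isolated)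
19 | 2,4-bis[4-(benzyloxy)benzyl]-4-{(E)-1-[4-(benzyloxy)phenyl]-5-(3-methoxyphenyl)pent-2-en-3-yl}-3-methoxycyclobut-2-en-1-one (racemic) | O=C1C(Cc2ccc(OCc3ccccc3)cc2)=C(OC)C1(Cc1ccc(OCc2ccccc2)cc1)/C(CCc1cccc(OC)c1)=C/Cc1ccc(OCc2ccccc2)cc1 | intermediate (not isolated)
20 | (3E,5E)-2,4-bis[4-(benzyloxy)benzyl]-7-[4-(benzyloxy)phenyl]-3-methoxy-5-[2-(3-methoxyphenyl)ethyl]hepta-1,3,5-trien-1-one | O=C=C(Cc1ccc(OCc2ccccc2)cc1)/C(OC)=C(Cc1ccc(OCc2ccccc2)cc1)\C(CCc1cccc(OC)c1)=C\Cc1ccc(OCc2ccccc2)cc1 | intermediate (not isolated)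
21 | 2,4,6-tris[4-(benzyloxy)benzyl]-3-methoxy-5-[2-(3-methoxyphenyl)ethyl]cyclohexa-2,4-dien-1-one (racemic) | O=C1C(Cc2ccc(OCc3ccccc3)cc2)=C(OC)C(Cc2ccc(OCc3ccccc3)cc2)=C(CCc2cccc(OC)c2)C1Cc1ccc(OCc2ccccc2)cc1 | intermediate (not isolated)
22 | 2,4,6-tris[4-(benzyloxy)benzyl]-3-methoxy-5-[2-(3-methoxyphenyl)ethyl]phenol | COc1cccc(CCc2c(Cc3ccc(OCc4ccccc4)cc3)c(O)c(Cc3ccc(OCc4ccccc4)cc3)c(OC)c2Cc2ccc(OCc3ccccc3)cc2)c1 | intermediate
23 | 2,4,6-tris(4-hydroxybenzyl)-3-methoxy-5-[2-(3-methoxyphenyl)ethyl]phenol | COc1cccc(CCc2c(Cc3ccc(O)cc3)c(O)c(Cc3ccc(O)cc3)c(OC)c2Cc2ccc(O)cc2)c1 | target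

**Step count and risk**

Total step count: 10. Longest linear sequence: 6 steps (1 or 3 → 23 through steps 1 or 2, 3, 5, 6, 9, 10).

Steps most likely to fail:

1. Step 9. The excited diazo ketone carries a benzylic CH2 on the diazo carbon, so a 1,2-hydride shift of the acyl carbene (or reaction from the s-trans conformer) may compete with alkenyl migration, and the congested vinylketene may dimerise before the [2+2]. The fallback reaches the same vinylketene thermally, with no carbene; it sets out from 2 and 17 and comes back at 22. Ester 2 would be saponified (LiOH, THF/H2O) to 3-[4-(benzyloxy)phenyl]propanoic acid F1 and converted with oxalyl chloride/cat. DMF into 3-[4-(benzyloxy)phenyl]propanoyl chloride F2. Slow addition of F2 to Et3N and 17 in CH2Cl2 would generate the ketene 3-[4-(benzyloxy)phenyl]prop-1-en-1-one F3, which the ynol ether should capture in a [2+2] cycloaddition to give 2,4-bis[4-(benzyloxy)benzyl]-3-methoxycyclobut-2-en-1-one F4. 1,2-Addition of [2-(3-methoxyphenyl)ethyl]magnesium bromide F5 (from commercial 1-(2-bromoethyl)-3-methoxybenzene, COc1cccc(CCBr)c1, and Mg) at −78 °C would give 2,4-bis[4-(benzyloxy)benzyl]-3-methoxy-1-[2-(3-methoxyphenyl)ethyl]cyclobut-2-en-1-ol F6. Dilute HCl would then hydrolyse the enol ether with allylic transposition to 2,4-bis[4-(benzyloxy)benzyl]-3-[2-(3-methoxyphenyl)ethyl]cyclobut-2-en-1-one F7. Heating F7 with 17 in toluene at 80–110 °C should open the cyclobutenone by 4π electrocyclic cleavage to vinylketene 18 and carry it through 19, 20 and 21 to 22.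

2. Step 5. The arylacetaldehyde may enolise and self-condense under the basic olefination, and the new double bond may migrate out of conjugation with the ketone into conjugation with the arene. The fallback is a Wittig reaction without added base; it sets out from 3 and comes back at 8. Bromide 3 and PPh3 (MeCN, reflux) would give [3-(3-methoxyphenyl)propyl]triphenylphosphonium bromide F8, and n-BuLi (THF, −78 °C) would convert it into [3-(3-methoxyphenyl)propylidene]triphenylphosphorane F9. Two equivalents of F9 would be acylated by 3-[4-(benzyloxy)phenyl]propanoyl chloride F2 (made from 2 through F1 as described above), one equivalent acting as the base, to give the acyl-stabilised ylide 1-[4-(benzyloxy)phenyl]-6-(3-methoxyphenyl)-4-(triphenyl-λ5-phosphanylidene)hexan-3-one F10. Heating F10 with 7 in toluene at 80–100 °C should give 8 with E selectivity.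

3. Step 8. The lithium acetylide may undergo electron transfer or halogen–metal exchange with the electron-rich benzylic bromide, and may isomerise the propargylic product to an allenyl ether by deprotonation. The fallback replaces the SN2 alkylation by a neutral cross-coupling; it sets out from 13 (and 14) and comes back at 17. Lithium methoxyacetylide 16, generated as in step 8, would be quenched with Bu3SnCl to give tributyl(methoxyethynyl)stannane F11. Stille coupling of F11 with 14 (Pd2(dba)3/AsPh3, THF, 50 °C) should then give 17.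

**Further compounds**

F1 | step 9 | 3-[4-(benzyloxy)phenyl]propanoic acid | OC(=O)CCc1ccc(OCc2ccccc2)cc1
F2 | step 9 | 3-[4-(benzyloxy)phenyl]propanoyl chloride | ClC(=O)CCc1ccc(OCc2ccccc2)cc1
F3 | step 9 | 3-[4-(benzyloxy)phenyl]prop-1-en-1-one | O=C=CCc1ccc(OCc2ccccc2)cc1
F4 | step 9 | 2,4-bis[4-(benzyloxy)benzyl]-3-methoxycyclobut-2-en-1-one (racemic) | COC1=C(Cc2ccc(OCc3ccccc3)cc2)C(=O)C1Cc1ccc(OCc2ccccc2)cc1
F5 | step 9 | [2-(3-methoxyphenyl)ethyl]magnesium bromide | COc1cccc(CC[Mg]Br)c1
F6 | step 9 | 2,4-bis[4-(benzyloxy)benzyl]-3-methoxy-1-[2-(3-methoxyphenyl)ethyl]cyclobut-2-en-1-ol (mixture of diastereomers) | COC1=C(Cc2ccc(OCc3ccccc3)cc2)C(O)(CCc2cccc(OC)c2)C1Cc1ccc(OCc2ccccc2)cc1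
F7 | step 9 | 2,4-bis[4-(benzyloxy)benzyl]-3-[2-(3-methoxyphenyl)ethyl]cyclobut-2-en-1-one (racemic) | O=C1C(Cc2ccc(OCc3ccccc3)cc2)=C(CCc2cccc(OC)c2)C1Cc1ccc(OCc2ccccc2)cc1
F8 | step 5 | [3-(3-methoxyphenyl)propyl]triphenylphosphonium bromide | COc1cccc(CCC[P+](c2ccccc2)(c2ccccc2)c2ccccc2)c1.[Br-]
F9 | step 5 | [3-(3-methoxyphenyl)propylidene]triphenylphosphorane | COc1cccc(CCC=P(c2ccccc2)(c2ccccc2)c2ccccc2)c1
F10 | step 5 | 1-[4-(benzyloxy)phenyl]-6-(3-methoxyphenyl)-4-(triphenyl-λ5-phosphanylidene)hexan-3-one | O=C(CCc1ccc(OCc2ccccc2)cc1)C(CCc1cccc(OC)c1)=P(c1ccccc1)(c1ccccc1)c1ccccc1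
F11 | step 8 | tributyl(methoxyethynyl)stannane | COC#C[Sn](CCCC)(CCCC)CCCC
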